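**Target:** desbromosceptrin (20), the all-trans (1R,2S,3S,4R) cyclobutane of the given SMILES. The route is 12 linear steps from the commercial meso bis-anhydride 1, built around a twofold enantiotopos-selective methanolysis; it is a paper proposal, not tested experimentally.

## Structural features

- The core is a cyclobutane whose four ring carbons are four contiguous stereocentres, all-trans (every substituent anti to both neighbours). In the numbering of 20, C1 and C4 carry the CH2–NH–C(O)–pyrrol-2-yl arms and are R; C2 and C3 carry the 2-aminoimidazol-4-yl rings and are S.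
- The core has a C2 axis through the midpoints of the C1–C4 and C2–C3 bonds. Only the bromine at C4 of one pyrrole breaks it, so the two CH2N carbons are homotopic in every symmetric precursor. The desbromo pattern therefore requires mono-functionalisation of homotopic groups, not a stereochemical decision.
- Each ring carbon carries exactly one exocyclic carbon: imidazole C4 on C2/C3 and the CH2N carbon on C1/C4. All four can be drawn at the carboxyl oxidation level, which maps the core onto cyclobutane-1,2,3,4-tetracarboxylic acid.
- The all-trans tetra-acid is achiral (S4). The chirality of 20 therefore lies only in which adjacent pair of ring carbons carries which kind of substituent. The key step exploits this: in the achiral cis,trans,cis bis-anhydride the choice of one carbonyl per anhydride ring fixes that pairing and, with it, the absolute configuration at C1–C4.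
- Fragile groups: the free 2-aminoimidazoles (basic, nucleophilic, very polar) should appear last. The C–Br bond of the bromopyrrole excludes hydrogenolysis and organolithium conditions. Ring carbons α to a carbonyl are epimerisable, which helps here because all-trans is the thermodynamic arrangement.
- The real difficulty is the enantiopure all-trans ring with pairwise-differentiated neighbours, and after that the differentiation of the two homotopic arms.

## Logic of the disconnections

**20 ⇒ 19.** The two carbamate N–C(O) bonds are cut last. The aminoimidazoles stay masked until a final acidolysis, to which amides, aryl bromide and ring stereocentres are inert. The forward demand is that no free primary amine coexists with the N-acyl imidazoles of 19, so both amides must already be in place.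

**19 ⇒ 17 + 18.** In each imidazole the N1–C5 and N3–C4 bonds are cut. C4 and C5 come from a C(O)–CH2Br unit on the ring, and N1–C2(N)–N3 comes from 18. Two heteroaromatic rings are reduced to two acyl groups. The forward step must condense twice without cross-linking the neighbouring ketones; epimerisation α to the ketones is harmless because all-trans is favoured.

**17 ⇒ 14 (through 16 and 15) ⇒ 13.** The C(O)–CH2Br bonds are cut (one-carbon homologation of carboxylic acids) and the acids are traced to methyl esters. The exocyclic carbons on C2/C3 become carboxyl carbons. The forward step must activate two trans carboxyls in the presence of amide and pyrrole N–H.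

**13 ⇒ 10 + 11; 10 ⇒ 9; 9 ⇒ 6 + 7.** The two amide C–N bonds are cut one after the other, and between them a CH2–N bond (azide for hydroxyl). The nitrogens are unmasked one at a time, so the unsymmetrical acylation pattern is not left to statistics. Each amine must be acylated as soon as it is set free.

**6 ⇒ 5 ⇒ 4.** The CH2–N3 bond and the O–S bond are cut back to the diol. Its two CH2OH groups are homotopic, so the forward step must mono-functionalise better than statistically. From 4 backwards every intermediate is C2-symmetric.

**4 ⇒ 3.** No skeletal bond is cut; the CH2OH carbons are traced to carboxylic acids. The acid/ester difference is the only distinction the key step creates, and the forward reduction must read it chemoselectively.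

**3 ⇒ 2.** No bond is cut; the configuration at the two ester-bearing carbons is inverted, all-trans back to cis,trans,cis. That arrangement is the one of two cis-fused anhydride rings. The forward epimerisation must touch only the ester-bearing carbons.

**2 ⇒ 1 (key).** The two ester C–O bonds are cut and each cis pair of carboxyls is closed to an anhydride. The ring, its eight core carbons and all four stereocentres go back to one achiral commodity compound. The forward step must select the same enantiotopic carbonyl in both rings. In one sentence: twofold alkaloid-controlled enantiotopos-selective methanolysis of the achiral bis-anhydride 1. That sentence does not describe a [2+2] photocycloaddition of two alkenes, the route most chemists would draw first.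

## Other disconnections considered

**Alternative 1:** the first idea, a biomimetic head-to-head [2+2].
- Cut: C2–C3 and C1–C4 of 20, giving the alkenes clathrodin (A1) and hymenidin (A2).
- Forward key step: crossed photochemical (or sensitised) [2+2] of A1 with A2.
- Grounds for rejection: nothing in A1 or A2 enforces head-to-head over head-to-tail or all-trans over cis. Both alkene faces are equivalent, so there is no handle for absolute configuration. E/Z isomerisation is the expected main decay channel of such styrene-like aminoimidazole alkenes. A crossed reaction of two near-identical alkenes should also give the two homodimers beside 20 in a statistical mixture.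

**Alternative 2:** union of two like-polarity carbons.
- Cut: the C2–C3 bond of 20, giving the open-chain diester dimethyl (3S,4S)-3,4-bis[(benzyloxy)methyl]hexanedioate (A3).
- Forward key step: intramolecular oxidative coupling of the bis-enolate of A3 (LDA, then I2 or a Cu(II) salt) to the cyclobutane dimethyl (1S,2S,3R,4R)-3,4-bis[(benzyloxy)methyl]cyclobutane-1,2-dicarboxylate (A4).
- Grounds for rejection: the strained ring has to be built in the C–C bond-forming step by a 4-exo closure, against intermolecular coupling and α-halogenation. A3 needs its own asymmetric synthesis for its two stereocentres. The two new centres would still have to be equilibrated, and from A4 onward the sequence is no shorter than from 4. The chosen plan buys the ring and sets the stereochemistry in its first step.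

**Alternative 3:** ring contraction with nitrogen extrusion.
- Cut: again the C2–C3 bond, but the two carbons are joined through nitrogen in the pyrrolidine dimethyl (2R,3R,4R,5R)-3,4-bis[(benzyloxy)methyl]pyrrolidine-2,5-dicarboxylate (A5).
- Forward key step: oxidative N-amination and loss of N2 with collapse of the resulting 1,4-biradical to A4.
- Grounds for rejection: A5 is an all-trans, 2,5-trans pyrrolidine with four stereocentres and is no easier than the target core, since azomethine ylide cycloadditions give the 2,5-cis series. A biradical flanked by two ester-stabilised termini can fragment to two acrylates or lose stereochemical memory before it closes. No step is saved.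

Key step: step 1

**Assumptions (remarks on the chemistry):**
- The sense of induction of the alkaloid-mediated methanolysis on 1 is taken to be the one that esterifies the carbonyls on C3 and C4 of 2 with quinidine. If it is the opposite, quinine (the pseudo-enantiomer) is used in step 1 and nothing else changes.
- The Boc group in 19 is drawn on the ring nitrogen remote from the cyclobutane. Its position is irrelevant, because step 12 removes it.
- 1, 7, 11 and 18 are taken as purchased.

## Route

Step 1
Reactants: 1 cyclobutane-1,2,3,4-tetracarboxylic 1,2:3,4-dianhydride (cis,trans,cis; meso)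
Product: 2 (1R,2R,3R,4R)-3,4-bis(methoxycarbonyl)cyclobutane-1,2-dicarboxylic acid
Conditions: quinidine (2.2 equiv), MeOH (6 equiv), toluene/THF, −55 °C; 2 M HCl work-up (alkaloid recovered)
Reagents that add atoms: methanol, SMILES CO
Why: Cinchona alkaloid-mediated enantiotopos-selective alcoholysis of a meso cyclic anhydride (general-base activation of methanol by the quinuclidine nitrogen inside the chiral pocket of the alkaloid) is a known reaction of cis-fused succinic anhydrides, the cyclobutane-fused parent included, and is applied here to both rings of 1. 1 is achiral (C2h): the two carbonyls within one anhydride ring are enantiotopic, while the C2 axis through the midpoints of the two ring bonds not spanned by an anhydride makes the preferred carbonyl of one ring homotopic with the preferred carbonyl of the other, so the same local preference exercised twice should give the head-to-head C2-symmetric diester 2 and not the centrosymmetric head-to-tail isomer. No ring is closed and no C–C bond is formed; the two five-membered anhydride rings are opened by addition–elimination at acyl carbon and the cis,trans,cis cyclobutane is carried over unchanged. No sp3 centre is created: the four ring carbons, which are pairwise of opposite sense in achiral 1, all become stereocentres of one absolute sense (1R,2R,3R,4R) through the choice of carbonyl, and the only controlling element is the alkaloid (quinidine versus quinine). The selectivity needed is enantiotopic-group selectivity at each ring; a wrong choice at one ring gives a meso diastereomer and not the enantiomer, so the enantiomeric purity of 2 should exceed the selectivity of a single opening and the error is removable as a diastereomer. The rigid cis-fused bicyclic anhydrides, the absence of further substituents on the ring carbons and the distance between the two rings should make each opening behave like that of the simple cyclobutane anhydride. In one operation on a commodity chemical the step should thus settle the absolute configuration of the core and the adjacent pairing of the two kinds of substituents, which is the only source of chirality in 20.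

Step 2
Reactants: 2 (1R,2R,3R,4R)-3,4-bis(methoxycarbonyl)cyclobutane-1,2-dicarboxylic acid
Product: 3 (1R,2R,3S,4S)-3,4-bis(methoxycarbonyl)cyclobutane-1,2-dicarboxylic acid
Conditions: NaOMe (6 equiv), MeOH, reflux; 2 M HCl to pH 2
Reagents that add atoms: none
Why: Base-mediated epimerisation of a hemiester: in the dicarboxylate only the two ester-bearing carbons can be deprotonated by methoxide (ester enolates), so exactly C3 and C4 invert and the cis,trans,cis isomer is funnelled to the all-trans isomer, the thermodynamic one with no cis neighbours, while the carboxylate-bearing carbons keep the configuration fixed in step 1.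

Step 3
Reactants: 3 (1R,2R,3S,4S)-3,4-bis(methoxycarbonyl)cyclobutane-1,2-dicarboxylic acid
Product: 4 dimethyl (1S,2S,3R,4R)-3,4-bis(hydroxymethyl)cyclobutane-1,2-dicarboxylate
Conditions: BH3·SMe2 (3 equiv), THF, 0 °C to rt; MeOH quench
Reagents that add atoms: none
Why: Chemoselective borane reduction of carboxylic acids in the presence of esters (acyloxyborane pathway); no stereocentre is touched, and since each CH2OH is trans to the neighbouring ester the γ-lactone of a cis hydroxy ester cannot close.

Step 4
Reactants: 4 dimethyl (1S,2S,3R,4R)-3,4-bis(hydroxymethyl)cyclobutane-1,2-dicarboxylate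
Product: 5 dimethyl (1S,2S,3R,4R)-3-(hydroxymethyl)-4-{[(4-methylbenzenesulfonyl)oxy]methyl}cyclobutane-1,2-dicarboxylate
Conditions: TsCl (1.1 equiv), Ag2O (1.5 equiv), KI (0.2 equiv), CH2Cl2, 0 °C to rt
Reagents that add atoms: p-toluenesulfonyl chloride, SMILES Cc1ccc(cc1)S(Cl)(=O)=O
Why: Silver(I) oxide-mediated monotosylation of a symmetrical diol: the two CH2OH groups are homotopic, and the internal hydrogen bond of the 1,4-diol makes one hydroxyl more acidic and leaves the other unactivated after the first sulfonylation, so the mono-tosylate should predominate over the statistical distribution; this step breaks the C2 axis for the unsymmetrical acylation pattern.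

Step 5
Reactants: 5 dimethyl (1S,2S,3R,4R)-3-(hydroxymethyl)-4-{[(4-methylbenzenesulfonyl)oxy]methyl}cyclobutane-1,2-dicarboxylate
Product: 6 dimethyl (1S,2S,3R,4R)-3-(azidomethyl)-4-(hydroxymethyl)cyclobutane-1,2-dicarboxylate
Conditions: NaN3 (1.5 equiv), DMF, 50 °C
Reagents that add atoms: sodium azide, SMILES [Na+].[N-]=[N+]=[N-]
Why: SN2 displacement of a primary tosylate by azide; cyclisation of the free hydroxyl onto the tosylate is disfavoured because the tetrahydrofuran would be trans-fused to the four-membered ring.

Step 6
Reactants: 6 dimethyl (1S,2S,3R,4R)-3-(azidomethyl)-4-(hydroxymethyl)cyclobutane-1,2-dicarboxylate; 7 2,2,2-trichloro-1-(1H-pyrrol-2-yl)ethan-1-one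
Product: 9 dimethyl (1S,2S,3R,4R)-3-(hydroxymethyl)-4-{[(1H-pyrrole-2-carbonyl)amino]methyl}cyclobutane-1,2-dicarboxylate, via amino alcohol 8 (not isolated)
Conditions: PMe3 (1.2 equiv), THF, rt, then H2O; concentrate; 7 (1.05 equiv), Et3N, MeCN, rt
Reagents that add atoms: none
Why: Staudinger reduction of the azide followed at once by haloform-type N-acylation with the trichloromethyl ketone (chloroform as leaving group), which is selective for the primary amine over the alcohol and the pyrrole N–H; immediate acylation should leave no time for lactamisation onto the cis-1,3 ester.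

Step 7
Reactants: 9 dimethyl (1S,2S,3R,4R)-3-(hydroxymethyl)-4-{[(1H-pyrrole-2-carbonyl)amino]methyl}cyclobutane-1,2-dicarboxylate
Product: 10 dimethyl (1S,2S,3R,4R)-3-(azidomethyl)-4-{[(1H-pyrrole-2-carbonyl)amino]methyl}cyclobutane-1,2-dicarboxylate
Conditions: PPh3, DIAD, (PhO)2P(O)N3 (1.5 equiv each), THF, 0 °C to rt
Reagents that add atoms: diphenylphosphoryl azide, SMILES [N-]=[N+]=NP(=O)(Oc1ccccc1)Oc1ccccc1
Why: Mitsunobu azidation of a primary alcohol (SN2 at CH2, no stereocentre involved); amide and pyrrole N–H are too weakly acidic to compete as Mitsunobu nucleophiles, and intramolecular N-alkylation would need a trans-fused five-membered ring.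

Step 8
Reactants: 10 dimethyl (1S,2S,3R,4R)-3-(azidomethyl)-4-{[(1H-pyrrole-2-carbonyl)amino]methyl}cyclobutane-1,2-dicarboxylate; 11 1-(4-bromo-1H-pyrrol-2-yl)-2,2,2-trichloroethan-1-one
Product: 13 dimethyl (1S,2S,3R,4R)-3-{[(4-bromo-1H-pyrrole-2-carbonyl)amino]methyl}-4-{[(1H-pyrrole-2-carbonyl)amino]methyl}cyclobutane-1,2-dicarboxylate, via primary amine 12 (not isolated)
Conditions: PMe3 (1.2 equiv), THF, rt, then H2O; concentrate; 11 (1.05 equiv), Et3N, MeCN, rt
Reagents that add atoms: none
Why: Same Staudinger reduction and haloform-type acylation as in step 6, now with the brominated acyl donor; phosphine reduction leaves the aryl bromide intact, which hydrogenation would not guarantee.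

Step 9
Reactants: 13 dimethyl (1S,2S,3R,4R)-3-{[(4-bromo-1H-pyrrole-2-carbonyl)amino]methyl}-4-{[(1H-pyrrole-2-carbonyl)amino]methyl}cyclobutane-1,2-dicarboxylate
Product: 14 (1S,2S,3R,4R)-3-{[(4-bromo-1H-pyrrole-2-carbonyl)amino]methyl}-4-{[(1H-pyrrole-2-carbonyl)amino]methyl}cyclobutane-1,2-dicarboxylic acid
Conditions: LiOH·H2O (4 equiv), THF/MeOH/H2O, rt to 40 °C; 1 M HCl to pH 2–3
Reagents that add atoms: lithium hydroxide, SMILES [Li+].[OH-]
Why: Saponification of the methyl esters; the pyrrole amides and the aryl bromide are stable, and any epimerisation α to the carboxyl groups can only return the thermodynamic all-trans isomer.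

Step 10
Reactants: 14 (1S,2S,3R,4R)-3-{[(4-bromo-1H-pyrrole-2-carbonyl)amino]methyl}-4-{[(1H-pyrrole-2-carbonyl)amino]methyl}cyclobutane-1,2-dicarboxylic acid
Product: 17 4-bromo-N-{[(1R,2S,3S,4R)-2,3-bis(bromoacetyl)-4-{[(1H-pyrrole-2-carbonyl)amino]methyl}cyclobutyl]methyl}-1H-pyrrole-2-carboxamide, via bis(isobutyl carbonic) anhydride 15 (not isolated), via bis(diazoketone) 16 (not isolated)
Conditions: i-BuOCOCl (2.2 equiv), N-methylmorpholine (2.2 equiv), THF, −15 °C; CH2N2 (excess), Et2O, 0 °C to rt; 48% aq HBr, 0 °C
Reagents that add atoms: diazomethane, SMILES C=[N+]=[N-]; hydrogen bromide, SMILES Br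
Why: Arndt–Eistert-type diazoketone formation followed by hydrobromination (Nierenstein-type halomethyl ketone synthesis): the trans carboxyls cannot close to a cyclic anhydride, so each is activated separately, acylates diazomethane and is converted to the bromomethyl ketone with loss of N2; amide and pyrrole N–H are not acidic enough to be methylated by diazomethane.

Step 11
Reactants: 17 4-bromo-N-{[(1R,2S,3S,4R)-2,3-bis(bromoacetyl)-4-{[(1H-pyrrole-2-carbonyl)amino]methyl}cyclobutyl]methyl}-1H-pyrrole-2-carboxamide; 18 N-(tert-butoxycarbonyl)guanidine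
Product: 19 di-tert-butyl 4,4'-[(1S,2S,3R,4R)-3-{[(4-bromo-1H-pyrrole-2-carbonyl)amino]methyl}-4-{[(1H-pyrrole-2-carbonyl)amino]methyl}cyclobutane-1,2-diyl]bis(2-amino-1H-imidazole-1-carboxylate)
Conditions: 18 (6 equiv), DMF, rt
Reagents that add atoms: none
Why: Condensation of an α-bromoketone with Boc-guanidine (N-alkylation, cyclisation onto the ketone, dehydration) is the standard construction of Boc-protected 2-aminoimidazoles; the excess of 18 serves as base and suppresses bridging of the two ketones, and base-induced epimerisation α to the ketones can only favour the all-trans ring.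

Step 12
Reactants: 19 di-tert-butyl 4,4'-[(1S,2S,3R,4R)-3-{[(4-bromo-1H-pyrrole-2-carbonyl)amino]methyl}-4-{[(1H-pyrrole-2-carbonyl)amino]methyl}cyclobutane-1,2-diyl]bis(2-amino-1H-imidazole-1-carboxylate)
Product: 20 desbromosceptrin, 4-bromo-N-{[(1R,2S,3S,4R)-2,3-bis(2-amino-1H-imidazol-4-yl)-4-{[(1H-pyrrole-2-carbonyl)amino]methyl}cyclobutyl]methyl}-1H-pyrrole-2-carboxamide
Conditions: TFA/CH2Cl2 (1:1), rt; concentrate; neutralise (aq NaHCO3 or basic resin), reversed-phase purification
Reagents that add atoms: none
Why: Acidolysis of the two Boc groups (loss of isobutene and CO2); acylpyrrole amides, the aryl bromide and the ring stereocentres, none of which is any longer α to a carbonyl, are stable to TFA.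

## Compound list

1 | cyclobutane-1,2,3,4-tetracarboxylic 1,2:3,4-dianhydride (cis,trans,cis; meso, achiral) | O=C2[C@H]1[C@@H](C(=O)O2)[C@H](C(=O)O3)[C@@H]1C3=O | starting material
2 | (1R,2R,3R,4R)-3,4-bis(methoxycarbonyl)cyclobutane-1,2-dicarboxylic acid (cis,trans,cis) | OC(=O)[C@H]1[C@@H](C(=O)OC)[C@H](C(=O)OC)[C@@H]1C(=O)O | intermediate
3 | (1R,2R,3S,4S)-3,4-bis(methoxycarbonyl)cyclobutane-1,2-dicarboxylic acid (all-trans) | OC(=O)[C@H]1[C@H](C(=O)OC)[C@@H](C(=O)OC)[C@@H]1C(=O)O | intermediate
4 | dimethyl (1S,2S,3R,4R)-3,4-bis(hydroxymethyl)cyclobutane-1,2-dicarboxylate | OC[C@H]1[C@H](C(=O)OC)[C@@H](C(=O)OC)[C@@H]1CO | intermediate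
5 | dimethyl (1S,2S,3R,4R)-3-(hydroxymethyl)-4-{[(4-methylbenzenesulfonyl)oxy]methyl}cyclobutane-1,2-dicarboxylate | Cc1ccc(cc1)S(=O)(=O)OC[C@H]1[C@H](C(=O)OC)[C@@H](C(=O)OC)[C@@H]1CO | intermediate
6 | dimethyl (1S,2S,3R,4R)-3-(azidomethyl)-4-(hydroxymethyl)cyclobutane-1,2-dicarboxylate | [N-]=[N+]=NC[C@H]1[C@H](C(=O)OC)[C@@H](C(=O)OC)[C@@H]1CO | intermediate
7 | 2,2,2-trichloro-1-(1H-pyrrol-2-yl)ethan-1-one | O=C(c1ccc[nH]1)C(Cl)(Cl)Cl | starting material
8 | dimethyl (1S,2S,3R,4R)-3-(aminomethyl)-4-(hydroxymethyl)cyclobutane-1,2-dicarboxylate | NC[C@H]1[C@H](C(=O)OC)[C@@H](C(=O)OC)[C@@H]1CO | intermediate (not isolated)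
9 | dimethyl (1S,2S,3R,4R)-3-(hydroxymethyl)-4-{[(1H-pyrrole-2-carbonyl)amino]methyl}cyclobutane-1,2-dicarboxylate | O=C(NC[C@H]1[C@H](C(=O)OC)[C@@H](C(=O)OC)[C@@H]1CO)c1ccc[nH]1 | intermediate
10 | dimethyl (1S,2S,3R,4R)-3-(azidomethyl)-4-{[(1H-pyrrole-2-carbonyl)amino]methyl}cyclobutane-1,2-dicarboxylate | O=C(NC[C@H]1[C@H](C(=O)OC)[C@@H](C(=O)OC)[C@@H]1CN=[N+]=[N-])c1ccc[nH]1 | intermediate
11 | 1-(4-bromo-1H-pyrrol-2-yl)-2,2,2-trichloroethan-1-one | O=C(c1cc(Br)c[nH]1)C(Cl)(Cl)Cl | starting material
12 | dimethyl (1S,2S,3R,4R)-3-(aminomethyl)-4-{[(1H-pyrrole-2-carbonyl)amino]methyl}cyclobutane-1,2-dicarboxylate | O=C(NC[C@H]1[C@H](C(=O)OC)[C@@H](C(=O)OC)[C@@H]1CN)c1ccc[nH]1 | intermediate (not isolated)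
13 | dimethyl (1S,2S,3R,4R)-3-{[(4-bromo-1H-pyrrole-2-carbonyl)amino]methyl}-4-{[(1H-pyrrole-2-carbonyl)amino]methyl}cyclobutane-1,2-dicarboxylate | O=C(NC[C@H]1[C@H](C(=O)OC)[C@@H](C(=O)OC)[C@@H]1CNC(=O)c1cc(Br)c[nH]1)c1ccc[nH]1 | intermediate
14 | (1S,2S,3R,4R)-3-{[(4-bromo-1H-pyrrole-2-carbonyl)amino]methyl}-4-{[(1H-pyrrole-2-carbonyl)amino]methyl}cyclobutane-1,2-dicarboxylic acid | O=C(NC[C@H]1[C@H](C(=O)O)[C@@H](C(=O)O)[C@@H]1CNC(=O)c1cc(Br)c[nH]1)c1ccc[nH]1 | intermediate
15 | bis(isobutyl carbonic) mixed anhydride of 14 | O=C(NC[C@H]1[C@H](C(=O)OC(=O)OCC(C)C)[C@@H](C(=O)OC(=O)OCC(C)C)[C@@H]1CNC(=O)c1cc(Br)c[nH]1)c1ccc[nH]1 | intermediate (not isolated)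
16 | 4-bromo-N-{[(1R,2S,3S,4R)-2,3-bis(diazoacetyl)-4-{[(1H-pyrrole-2-carbonyl)amino]methyl}cyclobutyl]methyl}-1H-pyrrole-2-carboxamide | O=C(NC[C@H]1[C@H](C(=O)C=[N+]=[N-])[C@@H](C(=O)C=[N+]=[N-])[C@@H]1CNC(=O)c1cc(Br)c[nH]1)c1ccc[nH]1 | intermediate (not isolated)
17 | 4-bromo-N-{[(1R,2S,3S,4R)-2,3-bis(bromoacetyl)-4-{[(1H-pyrrole-2-carbonyl)amino]methyl}cyclobutyl]methyl}-1H-pyrrole-2-carboxamide | O=C(NC[C@H]1[C@H](C(=O)CBr)[C@@H](C(=O)CBr)[C@@H]1CNC(=O)c1cc(Br)c[nH]1)c1ccc[nH]1 | intermediate
18 | N-(tert-butoxycarbonyl)guanidine | CC(C)(C)OC(=O)NC(N)=N | starting material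
19 | di-tert-butyl 4,4'-[(1S,2S,3R,4R)-3-{[(4-bromo-1H-pyrrole-2-carbonyl)amino]methyl}-4-{[(1H-pyrrole-2-carbonyl)amino]methyl}cyclobutane-1,2-diyl]bis(2-amino-1H-imidazole-1-carboxylate) | O=C(NC[C@H]1[C@H](c2cn(C(=O)OC(C)(C)C)c(N)n2)[C@@H](c2cn(C(=O)OC(C)(C)C)c(N)n2)[C@@H]1CNC(=O)c1cc(Br)c[nH]1)c1ccc[nH]1 | intermediate
20 | desbromosceptrin, 4-bromo-N-{[(1R,2S,3S,4R)-2,3-bis(2-amino-1H-imidazol-4-yl)-4-{[(1H-pyrrole-2-carbonyl)amino]methyl}cyclobutyl]methyl}-1H-pyrrole-2-carboxamide | Nc1ncc([C@H]2[C@H](CNC(=O)c3ccc[nH]3)[C@@H](CNC(=O)c3cc(Br)c[nH]3)[C@@H]2c2cnc(N)[nH]2)[nH]1 | target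

## Step count and least certain steps

Total step count: 12. Longest linear sequence: 12 (fully linear from 1; 7, 11 and 18 are purchased).

**Step 1 (key step).**
- What may go wrong: the poor solubility of 1 in the non-polar medium may force a slow heterogeneous reaction. An unselective background methanolysis and a lower group selectivity in the second ring opening (the first ring then carries an ammonium carboxylate) would erode the enantiotopic-group selection and raise the share of the meso isomer.
- Fallback (classical resolution, sets out from 1 and comes back at 3): uncatalysed methanolysis of 1 (MeOH, Et3N, rt) should give the head-to-head diester as a racemate, 2 together with its enantiomer (1S,2S,3S,4S)-3,4-bis(methoxycarbonyl)cyclobutane-1,2-dicarboxylic acid F1, beside the meso head-to-tail isomer 2,4-bis(methoxycarbonyl)cyclobutane-1,3-dicarboxylic acid F2. The conditions of step 2 convert only the head-to-head pair into all-trans acids, 3 and its enantiomer (1S,2S,3R,4R)-3,4-bis(methoxycarbonyl)cyclobutane-1,2-dicarboxylic acid F3. F2 cannot become all-trans by inversion of ester-bearing carbons alone and remains a separable diastereomer. Fractional crystallisation of the bis(1-phenylethylammonium) salt of 3 F4 (using whichever enantiomer of the amine makes this salt less soluble than that of F3) and acidification return 3.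

**Step 2.**
- What may go wrong: slow or incomplete inversion at hindered ester carbons of a dianion; exchange of ester and carboxylate between cis neighbours through a transient anhydride, which would scramble the pairing and lower the enantiomeric purity; retro-Michael opening of the ring enolate.
- Fallback (sets out from 2 and comes back at 4): 2 is first reduced with BH3·SMe2 to the cis hydroxy ester dimethyl (1R,2R,3R,4R)-3,4-bis(hydroxymethyl)cyclobutane-1,2-dicarboxylate F5. This should lactonise (cat. TsOH if needed) to the cis,trans,cis bis-γ-lactone 4,9-dioxatricyclo[5.3.0.0^2,6]decane-3,10-dione F6. NaOMe in MeOH then opens the lactones reversibly, the open ester epimerises, and the trans hydroxy ester, which cannot re-lactonise, accumulates as 4. Only the carbonyl-bearing carbons can invert in this sequence and no carboxylate is present.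

**Step 4.**
- What may go wrong: loss of mono-selectivity (bis-sulfonylation) if the flanking esters disturb the internal hydrogen bond on which the selectivity rests.
- Fallback (differentiation at the amine stage, sets out from 4 and comes back at 12): double Mitsunobu azidation of 4 (PPh3, DIAD, diphenylphosphoryl azide) gives dimethyl (1S,2S,3R,4R)-3,4-bis(azidomethyl)cyclobutane-1,2-dicarboxylate F7. Staudinger reduction gives dimethyl (1S,2S,3R,4R)-3,4-bis(aminomethyl)cyclobutane-1,2-dicarboxylate F8. Slow addition of 7 in deficiency, with recovery of unreacted F8, gives the mono-amide 12, which is acylated with 11 as in the second half of step 8 to give 13.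

**Step 10.**
- What may go wrong: incomplete double activation, hydrolysis of the mixed anhydride, or acylation of a pyrrole nitrogen by the chloroformate; the handling of diazomethane limits scale.
- Fallback (sulfoxonium route, sets out from 13, skips step 9 and comes back at 17): 13 is treated with excess dimethylsulfoxonium methylide (Me3S(O)I, KOtBu, THF; the excess covers the four N–H) to give the bis(β-keto sulfoxonium ylide) 4-bromo-N-{[(1R,2S,3S,4R)-2,3-bis[(dimethyloxo-λ6-sulfanylidene)acetyl]-4-{[(1H-pyrrole-2-carbonyl)amino]methyl}cyclobutyl]methyl}-1H-pyrrole-2-carboxamide F9. HBr (or LiBr/MsOH) then displaces dimethyl sulfoxide to give 17.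

**Step 11.**
- What may go wrong: bridging of the two neighbouring bromoketones by one guanidine, over-alkylation, or base-induced side reactions of the α-bromoketones (Favorskii-type pathways, elimination).
- Fallback (aminoketone–cyanamide route, sets out from 17 and comes back at 20, step 12 not needed): displacement with sodium diformylamide (MeCN) gives the bis(diformylaminomethyl ketone) 4-bromo-N-{[(1R,2S,3S,4R)-2,3-bis[(diformylamino)acetyl]-4-{[(1H-pyrrole-2-carbonyl)amino]methyl}cyclobutyl]methyl}-1H-pyrrole-2-carboxamide F10. HCl in MeOH gives the bis(aminomethyl ketone) dihydrochloride 4-bromo-N-{[(1R,2S,3S,4R)-2,3-bis(aminoacetyl)-4-{[(1H-pyrrole-2-carbonyl)amino]methyl}cyclobutyl]methyl}-1H-pyrrole-2-carboxamide dihydrochloride F11. Condensation with cyanamide (NC#N) in water at pH about 4.5 and 95 °C closes both 2-aminoimidazoles and gives 20 directly.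

## Further compounds

F1 | step 1 | (1S,2S,3S,4S)-3,4-bis(methoxycarbonyl)cyclobutane-1,2-dicarboxylic acid (enantiomer of 2) | OC(=O)[C@@H]1[C@H](C(=O)OC)[C@@H](C(=O)OC)[C@H]1C(=O)O
F2 | step 1 | meso-2,4-bis(methoxycarbonyl)cyclobutane-1,3-dicarboxylic acid (cis,trans,cis head-to-tail isomer) | OC(=O)[C@H]1[C@@H](C(=O)OC)[C@H](C(=O)O)[C@@H]1C(=O)OC
F3 | step 1 | (1S,2S,3R,4R)-3,4-bis(methoxycarbonyl)cyclobutane-1,2-dicarboxylic acid (enantiomer of 3) | OC(=O)[C@@H]1[C@@H](C(=O)OC)[C@H](C(=O)OC)[C@H]1C(=O)O
F4 | step 1 | bis(1-phenylethylammonium) salt of 3 (one enantiomer of the amine; the structure does not show its hand) | CC([NH3+])c1ccccc1.CC([NH3+])c1ccccc1.[O-]C(=O)[C@H]1[C@H](C(=O)OC)[C@@H](C(=O)OC)[C@@H]1C(=O)[O-]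
F5 | step 2 | dimethyl (1R,2R,3R,4R)-3,4-bis(hydroxymethyl)cyclobutane-1,2-dicarboxylate (cis,trans,cis) | OC[C@H]1[C@@H](C(=O)OC)[C@H](C(=O)OC)[C@@H]1CO
F6 | step 2 | cis,trans,cis bis-γ-lactone, 4,9-dioxatricyclo[5.3.0.0^2,6]decane-3,10-dione | C2[C@H]1[C@@H](C(=O)O2)[C@H](C(=O)O3)[C@@H]1C3
F7 | step 4 | dimethyl (1S,2S,3R,4R)-3,4-bis(azidomethyl)cyclobutane-1,2-dicarboxylate | [N-]=[N+]=NC[C@H]1[C@H](C(=O)OC)[C@@H](C(=O)OC)[C@@H]1CN=[N+]=[N-]
F8 | step 4 | dimethyl (1S,2S,3R,4R)-3,4-bis(aminomethyl)cyclobutane-1,2-dicarboxylate | NC[C@H]1[C@H](C(=O)OC)[C@@H](C(=O)OC)[C@@H]1CN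
F9 | step 10 | bis(β-keto sulfoxonium ylide) of the 13 skeleton | O=C(NC[C@H]1[C@H](C(=O)C=S(C)(C)=O)[C@@H](C(=O)C=S(C)(C)=O)[C@@H]1CNC(=O)c1cc(Br)c[nH]1)c1ccc[nH]1
F10 | step 11 | bis(diformylaminomethyl ketone) | O=C(NC[C@H]1[C@H](C(=O)CN(C=O)C=O)[C@@H](C(=O)CN(C=O)C=O)[C@@H]1CNC(=O)c1cc(Br)c[nH]1)c1ccc[nH]1
F11 | step 11 | bis(aminomethyl ketone) dihydrochloride | O=C(NC[C@H]1[C@H](C(=O)C[NH3+])[C@@H](C(=O)C[NH3+])[C@@H]1CNC(=O)c1cc(Br)c[nH]1)c1ccc[nH]1.[Cl-].[Cl-]
A1 | alternative 1 | clathrodin, N-[(2E)-3-(2-amino-1H-imidazol-4-yl)prop-2-en-1-yl]-1H-pyrrole-2-carboxamide | Nc1ncc(/C=C/CNC(=O)c2ccc[nH]2)[nH]1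
A2 | alternative 1 | hymenidin, N-[(2E)-3-(2-amino-1H-imidazol-4-yl)prop-2-en-1-yl]-4-bromo-1H-pyrrole-2-carboxamide | Nc1ncc(/C=C/CNC(=O)c2cc(Br)c[nH]2)[nH]1
A3 | alternative 2 | dimethyl (3S,4S)-3,4-bis[(benzyloxy)methyl]hexanedioate | COC(=O)C[C@H](COCc1ccccc1)[C@@H](COCc1ccccc1)CC(=O)OC
A4 | alternative 2 | dimethyl (1S,2S,3R,4R)-3,4-bis[(benzyloxy)methyl]cyclobutane-1,2-dicarboxylate | COC(=O)[C@H]1[C@H](COCc2ccccc2)[C@@H](COCc2ccccc2)[C@@H]1C(=O)OC
A5 | alternative 3 | dimethyl (2R,3R,4R,5R)-3,4-bis[(benzyloxy)methyl]pyrrolidine-2,5-dicarboxylate | COC(=O)[C@H]1[C@H](COCc2ccccc2)[C@@H](COCc2ccccc2)[C@@H](N1)C(=O)OC
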